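**Retrosynthetic overview**
1. Numbering: ring A = dihydropyran (O1, C2–C6), ring B = lactone (O1, C2–C5), tetraene C1'–C8' from ring A to ring B. The C4'–C5' bond is cut (Stille) into dienylstannane 14 (ring A) and dienyl iodide 30 (ring B).
2. Ring A: O1–C2 is closed by 6-endo opening of the strained C2–C3 vinyl oxirane by the C6 hydroxyl, which is made in the same flask by CBS reduction of Z-enone 10. The oxirane comes from Sharpless epoxidation of dienol 5.
3. Enabling feature: O1 and the tertiary C3–OH of ring A are anti across C2–C3, so both C–O bonds map onto one E-derived oxirane. C2 is allylic to C1'=C2', and the Z ring alkene C4=C5 holds the C6 oxygen over C2.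
4. Ring B: the C5 oxygen lactonises onto the C2 amide after an Eschenmoser–Claisen rearrangement has set C3 and quaternary C4 from the (R)-solketal-derived carbinol. The ester α-carbon and C5 come from an Evans anti-aldol reaction.
5. Order of ring formation: ring A (step 8), ring B (step 17), tetraene union (step 20).

Key step: step 8

Remark: 1,1-dimethoxy-N,N-dimethylpropan-1-amine (the dimethyl acetal of N,N-dimethylpropanamide) is taken as a purchasable reagent.

**Fragment A (ring A)**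

Step 1
Reactants: 1 prop-2-yn-1-ol
Product: 2 (2E)-3-iodo-2-methylprop-2-en-1-ol
Conditions: Me3Al, Cp2ZrCl2 (25 mol %), CH2Cl2, 0 °C → rt; then I2, THF, −30 → 0 °C; aq. Na2S2O3/potassium sodium tartrate
Reagents that add atoms: trimethylaluminium, C[Al](C)C; iodine, II
Why: Negishi zirconium-catalysed carboalumination adds methyl and aluminium syn across the alkyne with aluminium at the terminus, and iodinolysis of the alkenylalane with retention fixes the E iodoalkene.

Step 2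
Reactants: 2 (2E)-3-iodo-2-methylprop-2-en-1-ol
Product: 4 ethyl (2E,4E)-5-iodo-2,4-dimethylpenta-2,4-dienoate, via (2E)-3-iodo-2-methylprop-2-enal 3 (not isolated)
Conditions: MnO2 (15 equiv), Ph3P=C(CH3)CO2Et, CH2Cl2, rt, one pot
Reagents that add atoms: ethyl 2-(triphenyl-λ5-phosphanylidene)propanoate, CCOC(=O)C(C)=P(c1ccccc1)(c1ccccc1)c1ccccc1
Why: MnO2 oxidises the allylic alcohol to the volatile enal 3, which the stabilised ylide traps in the same flask in an E-selective Wittig reaction (tandem oxidation–Wittig), so the 2E geometry that later defines the oxirane is set here.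

Step 3
Reactants: 4 ethyl (2E,4E)-5-iodo-2,4-dimethylpenta-2,4-dienoate
Product: 5 (2E,4E)-5-iodo-2,4-dimethylpenta-2,4-dien-1-ol
Conditions: i-Bu2AlH (2.2 equiv), CH2Cl2, −78 °C; aq. potassium sodium tartrate
Reagents that add atoms: none
Why: Two hydride equivalents from i-Bu2AlH reduce the conjugated ester in the 1,2 sense at −78 °C without touching the alkenyl iodide (ester reduction).

Step 4
Reactants: 5 (2E,4E)-5-iodo-2,4-dimethylpenta-2,4-dien-1-ol
Product: 6 [(2R,3R)-3-[(1E)-1-iodoprop-1-en-2-yl]-2-methyloxiran-2-yl]methanol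
Conditions: Ti(OiPr)4 (10 mol %), D-(−)-diethyl tartrate (12 mol %), t-BuOOH, 4 Å molecular sieves, CH2Cl2, −20 °C
Reagents that add atoms: tert-butyl hydroperoxide, CC(C)(C)OO
Why: Katsuki–Sharpless asymmetric epoxidation delivers oxygen only to the alkene held through the allylic alkoxide on the titanium–tartrate complex, and D-(−)-tartrate should give the (2R,3R)-oxirane by analogy with (E)-2-methyl-3-arylprop-2-en-1-ols (L-(+)-tartrate gives 2S,3S), which sets C3 and, before inversion, C2 of ring A.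

Step 5
Reactants: 6 [(2R,3R)-3-[(1E)-1-iodoprop-1-en-2-yl]-2-methyloxiran-2-yl]methanol
Product: 7 (2S,3R)-3-[(1E)-1-iodoprop-1-en-2-yl]-2-methyloxirane-2-carbaldehyde
Conditions: Dess–Martin periodinane, NaHCO3, CH2Cl2, 0 °C → rt
Reagents that add atoms: none
Why: Dess–Martin oxidation under bicarbonate buffer gives the aldehyde without acid that would open the vinyl oxirane, and the α-carbon is quaternary so it cannot epimerise.

Step 6
Reactants: 7 (2S,3R)-3-[(1E)-1-iodoprop-1-en-2-yl]-2-methyloxirane-2-carbaldehyde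
Product: 8 ethyl (2Z)-3-[(2R,3R)-3-[(1E)-1-iodoprop-1-en-2-yl]-2-methyloxiran-2-yl]-2-methylprop-2-enoate
Conditions: (CF3CH2O)2P(O)CH(CH3)CO2Et, KN(SiMe3)2, 18-crown-6, THF, −78 °C
Reagents that add atoms: ethyl 2-[bis(2,2,2-trifluoroethoxy)phosphoryl]propanoate, CCOC(=O)C(C)P(=O)(OCC(F)(F)F)OCC(F)(F)F
Why: In the Still–Gennari variant of the Horner–Wadsworth–Emmons reaction the trifluoroethyl phosphonate eliminates fast from the kinetically formed adduct, which should give the Z trisubstituted enoate that places C6 cis to C3 across C4=C5.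

Step 7
Reactants: 8 ethyl (2Z)-3-[(2R,3R)-3-[(1E)-1-iodoprop-1-en-2-yl]-2-methyloxiran-2-yl]-2-methylprop-2-enoate
Product: 10 (3Z)-4-[(2R,3R)-3-[(1E)-1-iodoprop-1-en-2-yl]-2-methyloxiran-2-yl]-3-methylbut-3-en-2-one, via Weinreb amide 9 (not isolated)
Conditions: MeNH(OMe)·HCl, i-PrMgCl, THF, −20 °C; then MeMgBr, −20 → 0 °C
Reagents that add atoms: methylmagnesium bromide, C[Mg]Br; N,O-dimethylhydroxylamine hydrochloride, CNOC.Cl (its atoms stay only in 9)
Why: The chloromagnesium amide of N,O-dimethylhydroxylamine converts the ester into Weinreb amide 9, whose chelated tetrahedral adduct with MeMgBr collapses only on work-up, so the reaction stops at the methyl ketone (Weinreb ketone synthesis).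

Step 8
Reactants: 10 (3Z)-4-[(2R,3R)-3-[(1E)-1-iodoprop-1-en-2-yl]-2-methyloxiran-2-yl]-3-methylbut-3-en-2-one
Product: 12 (2S,3R,6S)-2-[(1E)-1-iodoprop-1-en-2-yl]-3,5,6-trimethyl-3,6-dihydro-2H-pyran-3-ol, via epoxy alcohol 11 (not isolated)
Conditions: (R)-2-methyl-CBS-oxazaborolidine (0.5 equiv), catecholborane, toluene, −78 °C; MeOH; then (+)-camphor-10-sulfonic acid (10 mol %), CH2Cl2, −20 → 0 °C
Reagents that add atoms: none
Why: The oxazaborolidine–catecholborane complex binds the ketone with the bulky alkenyl arm away from the catalyst and delivers hydride to one face (Corey–Bakshi–Shibata reduction); after methanolysis of the borate, the acid protonates the oxirane and the new C6 hydroxyl opens it at C2 with inversion in a borderline SN2 process, the closest known type being the acid-catalysed hydroxy vinyl-epoxide cyclisation of Nicolaou. Ring A closes in the 6-endo-tet mode, driven by release of oxirane strain. C6 (S) is set by the (R)-catalyst, C2 (S) by inversion of the Sharpless-derived (R)-oxirane carbon, and C3 (R) is carried over unchanged as the liberated tertiary alcohol. The step needs attack at C2 and not 5-exo attack at the tertiary C3: the exocyclic C1'=C2' π bond can align with the breaking C2–O bond, whereas the endocyclic Z alkene lies in the plane of the dihydrofuran that exo attack would form and cannot stabilise C3. It also needs 1,2- over 1,4-reduction and survival of the alkenyl iodide, which catecholborane at −78 °C should secure. The Z geometry of C4=C5 from step 6 holds the C6 oxygen within bonding distance of C2.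

Step 9
Reactants: 12 (2S,3R,6S)-2-[(1E)-1-iodoprop-1-en-2-yl]-3,5,6-trimethyl-3,6-dihydro-2H-pyran-3-ol; 13 (E)-1,2-bis(tributylstannyl)ethene
Product: 14 (2S,3R,6S)-3,5,6-trimethyl-2-[(2E,4E)-5-(tributylstannyl)penta-2,4-dien-2-yl]-3,6-dihydro-2H-pyran-3-ol
Conditions: 13 (3 equiv), PdCl2(MeCN)2 (5 mol %), DMF, rt, dark
Reagents that add atoms: none
Why: Stille coupling of the alkenyl iodide with a threefold excess of the distannane transfers one stannylvinyl group with retention of both alkene geometries and leaves the tertiary alcohol free.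

**Fragment B (ring B)**

Step 10
Reactants: 15 [(4R)-2,2-dimethyl-1,3-dioxolan-4-yl]methanol
Product: 17 (2E)-3-[(4R)-2,2-dimethyl-1,3-dioxolan-4-yl]-2-methylprop-2-enal, via aldehyde 16 (not isolated)
Conditions: TEMPO (10 mol %), PhI(OAc)2, CH2Cl2, rt; then Ph3P=C(CH3)CHO, rt → 40 °C
Reagents that add atoms: 2-(triphenyl-λ5-phosphanylidene)propanal, CC(C=O)=P(c1ccccc1)(c1ccccc1)c1ccccc1
Why: The oxoammonium salt from TEMPO and PhI(OAc)2 oxidises the primary alcohol to aldehyde 16 without touching the acetonide, and the stabilised formyl ylide converts it in the same flask into the E enal (Wittig reaction), the stereocentre being carried over from (R)-solketal.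

Step 11
Reactants: 17 (2E)-3-[(4R)-2,2-dimethyl-1,3-dioxolan-4-yl]-2-methylprop-2-enal; 18 (4S)-4-benzyl-3-propanoyl-1,3-oxazolidin-2-one
Product: 20 (4S)-4-benzyl-3-[(2R,3S,4E)-5-[(4R)-2,2-dimethyl-1,3-dioxolan-4-yl]-3-hydroxy-2,4-dimethylpent-4-enoyl]-1,3-oxazolidin-2-one, via trimethylsilyl ether 19 (not isolated)
Conditions: MgCl2 (20 mol %), Et3N, Me3SiCl, EtOAc, rt; then 0.5 M HCl, THF, 0 °C
Reagents that add atoms: chlorotrimethylsilane, C[Si](C)(C)Cl (its atoms stay only in 19)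
Why: In the Evans MgCl2-catalysed direct aldol reaction the chelated Z magnesium enolate of the (S)-benzyl imide should add to the non-enolisable enal on the face away from the benzyl group through a boat-like transition state to give the anti adduct, silylation of the aldolate making the addition irreversible, which sets the ester α-carbon (R) and C5 (S) of ring B.

Step 12
Reactants: 20 (4S)-4-benzyl-3-[(2R,3S,4E)-5-[(4R)-2,2-dimethyl-1,3-dioxolan-4-yl]-3-hydroxy-2,4-dimethylpent-4-enoyl]-1,3-oxazolidin-2-one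
Product: 21 methyl (2R,3S,4E)-5-[(4R)-2,2-dimethyl-1,3-dioxolan-4-yl]-3-hydroxy-2,4-dimethylpent-4-enoate
Conditions: Mg(OMe)2 (1.2 equiv), MeOH/CH2Cl2, 0 °C
Reagents that add atoms: methanol, CO (delivered as Mg(OMe)2 in MeOH)
Why: Magnesium methoxide attacks the exocyclic imide carbonyl that is activated by chelation, so the auxiliary is exchanged for methoxide without retro-aldol cleavage (transesterification of an N-acyl oxazolidinone).

Step 13
Reactants: 21 methyl (2R,3S,4E)-5-[(4R)-2,2-dimethyl-1,3-dioxolan-4-yl]-3-hydroxy-2,4-dimethylpent-4-enoate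
Product: 22 methyl (2R,3S,4E)-3-[(tert-butyldimethylsilyl)oxy]-5-[(4R)-2,2-dimethyl-1,3-dioxolan-4-yl]-2,4-dimethylpent-4-enoate
Conditions: t-BuMe2SiOTf, 2,6-lutidine, CH2Cl2, −78 → 0 °C
Reagents that add atoms: tert-butyldimethylsilyl trifluoromethanesulfonate, CC(C)(C)[Si](C)(C)OS(=O)(=O)C(F)(F)F
Why: The silyl triflate with 2,6-lutidine silylates the hindered secondary alcohol so that it cannot take part in the later amide-acetal exchange (silyl ether protection).

Step 14
Reactants: 22 methyl (2R,3S,4E)-3-[(tert-butyldimethylsilyl)oxy]-5-[(4R)-2,2-dimethyl-1,3-dioxolan-4-yl]-2,4-dimethylpent-4-enoate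
Product: 23 methyl (2R,3S,4E,6R)-3-[(tert-butyldimethylsilyl)oxy]-6,7-dihydroxy-2,4-dimethylhept-4-enoate
Conditions: AcOH/H2O (4:1), 35 °C
Reagents that add atoms: none
Why: Aqueous acetic acid hydrolyses the terminal acetonide while the hindered secondary silyl ether and the methyl ester should survive (acetal hydrolysis).

Step 15
Reactants: 23 methyl (2R,3S,4E,6R)-3-[(tert-butyldimethylsilyl)oxy]-6,7-dihydroxy-2,4-dimethylhept-4-enoate
Product: 24 methyl (2R,3S,4E,6R)-3,7-bis[(tert-butyldimethylsilyl)oxy]-6-hydroxy-2,4-dimethylhept-4-enoate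
Conditions: t-BuMe2SiCl (1.05 equiv), imidazole, CH2Cl2, 0 °C
Reagents that add atoms: tert-butyldimethylsilyl chloride, CC(C)(C)[Si](C)(C)Cl
Why: The primary hydroxyl is silylated far faster than the secondary allylic one at 0 °C, which leaves the C7' carbinol free for the rearrangement (selective silylation).

Step 16
Reactants: 24 methyl (2R,3S,4E,6R)-3,7-bis[(tert-butyldimethylsilyl)oxy]-6-hydroxy-2,4-dimethylhept-4-enoate
Product: 26 methyl (2R,3S,4R,5R)-3-[(tert-butyldimethylsilyl)oxy]-4-[(1E)-3-[(tert-butyldimethylsilyl)oxy]prop-1-en-1-yl]-6-(dimethylamino)-2,4,5-trimethyl-6-oxohexanoate, via ketene N,O-acetal 25 (not isolated)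
Conditions: EtC(OMe)2NMe2 (6 equiv), xylenes, 140 °C, sealed tube
Reagents that add atoms: 1,1-dimethoxy-N,N-dimethylpropan-1-amine, CCC(OC)(OC)N(C)C
Why: Exchange with the amide acetal and loss of methanol give the Z ketene N,O-acetal 25, which should rearrange through a chair transition state with the silyloxymethyl group equatorial (Eschenmoser–Claisen [3,3]-sigmatropic rearrangement), so the R carbinol and the E alkene are translated into C3 (R), quaternary C4 (R) and the E C7'=C8' bond of ring B.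

Step 17
Reactants: 26 methyl (2R,3S,4R,5R)-3-[(tert-butyldimethylsilyl)oxy]-4-[(1E)-3-[(tert-butyldimethylsilyl)oxy]prop-1-en-1-yl]-6-(dimethylamino)-2,4,5-trimethyl-6-oxohexanoate
Product: 28 methyl (2R)-2-[(2S,3R,4R)-3-[(1E)-3-hydroxyprop-1-en-1-yl]-3,4-dimethyl-5-oxooxolan-2-yl]propanoate, via dihydroxy amide 27 (not isolated)
Conditions: p-TsOH·H2O (1.5 equiv), MeOH, 50 °C
Reagents that add atoms: none
Why: Acid in methanol removes both silyl ethers and the freed C5 hydroxyl then attacks the neighbouring dimethylamide with loss of dimethylamine, the quaternary C4 favouring the five-membered closure (acid-catalysed lactonisation of a γ-hydroxy amide).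

Step 18
Reactants: 28 methyl (2R)-2-[(2S,3R,4R)-3-[(1E)-3-hydroxyprop-1-en-1-yl]-3,4-dimethyl-5-oxooxolan-2-yl]propanoate
Product: 29 methyl (2R)-2-[(2S,3R,4R)-3,4-dimethyl-5-oxo-3-[(1E)-3-oxoprop-1-en-1-yl]oxolan-2-yl]propanoate
Conditions: MnO2 (20 equiv), CH2Cl2, rt
Reagents that add atoms: none
Why: MnO2 oxidises only the allylic alcohol to the E enal under neutral conditions (allylic oxidation).

Step 19
Reactants: 29 methyl (2R)-2-[(2S,3R,4R)-3,4-dimethyl-5-oxo-3-[(1E)-3-oxoprop-1-en-1-yl]oxolan-2-yl]propanoate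
Product: 30 methyl (2R)-2-[(2S,3R,4R)-3-[(1E,3E)-4-iodobuta-1,3-dien-1-yl]-3,4-dimethyl-5-oxooxolan-2-yl]propanoate
Conditions: CrCl2 (8 equiv), CHI3 (3 equiv), THF, 0 °C → rt
Reagents that add atoms: iodoform, IC(I)I
Why: The Takai olefination with the geminal dichromium species from CHI3 and CrCl2 converts the aldehyde into the E alkenyl iodide and tolerates lactone and ester.

**Union**

Step 20
Reactants: 14 (2S,3R,6S)-3,5,6-trimethyl-2-[(2E,4E)-5-(tributylstannyl)penta-2,4-dien-2-yl]-3,6-dihydro-2H-pyran-3-ol; 30 methyl (2R)-2-[(2S,3R,4R)-3-[(1E,3E)-4-iodobuta-1,3-dien-1-yl]-3,4-dimethyl-5-oxooxolan-2-yl]propanoate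
Product: 31 methyl (2R)-2-[(2S,3R,4R)-3-[(1E,3E,5E,7E)-8-[(2S,3R,6S)-3-hydroxy-3,5,6-trimethyl-3,6-dihydro-2H-pyran-2-yl]nona-1,3,5,7-tetraen-1-yl]-3,4-dimethyl-5-oxooxolan-2-yl]propanoate (CNP0193623.2)
Conditions: Pd2(dba)3 (5 mol %), AsPh3 (20 mol %), DMF/THF, rt, dark
Reagents that add atoms: none
Why: Stille coupling of the dienylstannane with the dienyl iodide under neutral conditions forms the C4'–C5' bond with retention of all four alkene geometries and leaves lactone, ester and tertiary alcohol untouched.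

**Compound list**

1 | prop-2-yn-1-ol | C#CCO | starting material
2 | (2E)-3-iodo-2-methylprop-2-en-1-ol | OC/C(C)=C/I | intermediate
3 | (2E)-3-iodo-2-methylprop-2-enal | O=C/C(C)=C/I | intermediate (not isolated)
4 | ethyl (2E,4E)-5-iodo-2,4-dimethylpenta-2,4-dienoate | CCOC(=O)/C(C)=C/C(C)=C/I | intermediate
5 | (2E,4E)-5-iodo-2,4-dimethylpenta-2,4-dien-1-ol | OC/C(C)=C/C(C)=C/I | intermediate
6 | [(2R,3R)-3-[(1E)-1-iodoprop-1-en-2-yl]-2-methyloxiran-2-yl]methanol | OC[C@@]1(C)O[C@@H]1/C(C)=C/I | intermediate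
7 | (2S,3R)-3-[(1E)-1-iodoprop-1-en-2-yl]-2-methyloxirane-2-carbaldehyde | O=C[C@@]1(C)O[C@@H]1/C(C)=C/I | intermediate
8 | ethyl (2Z)-3-[(2R,3R)-3-[(1E)-1-iodoprop-1-en-2-yl]-2-methyloxiran-2-yl]-2-methylprop-2-enoate | CCOC(=O)/C(C)=C\[C@@]1(C)O[C@@H]1/C(C)=C/I | intermediate
9 | (2Z)-3-[(2R,3R)-3-[(1E)-1-iodoprop-1-en-2-yl]-2-methyloxiran-2-yl]-N-methoxy-N,2-dimethylprop-2-enamide | CON(C)C(=O)/C(C)=C\[C@@]1(C)O[C@@H]1/C(C)=C/I | intermediate (not isolated)
10 | (3Z)-4-[(2R,3R)-3-[(1E)-1-iodoprop-1-en-2-yl]-2-methyloxiran-2-yl]-3-methylbut-3-en-2-one | CC(=O)/C(C)=C\[C@@]1(C)O[C@@H]1/C(C)=C/I | intermediate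
11 | (2S,3Z)-4-[(2R,3R)-3-[(1E)-1-iodoprop-1-en-2-yl]-2-methyloxiran-2-yl]-3-methylbut-3-en-2-ol | C[C@H](O)/C(C)=C\[C@@]1(C)O[C@@H]1/C(C)=C/I | intermediate (not isolated)
12 | (2S,3R,6S)-2-[(1E)-1-iodoprop-1-en-2-yl]-3,5,6-trimethyl-3,6-dihydro-2H-pyran-3-ol | I/C=C(\C)[C@@H]1O[C@@H](C)C(C)=C[C@@]1(C)O | intermediate
13 | (E)-1,2-bis(tributylstannyl)ethene | CCCC[Sn](CCCC)(CCCC)/C=C/[Sn](CCCC)(CCCC)CCCC | starting material
14 | (2S,3R,6S)-3,5,6-trimethyl-2-[(2E,4E)-5-(tributylstannyl)penta-2,4-dien-2-yl]-3,6-dihydro-2H-pyran-3-ol | CCCC[Sn](CCCC)(CCCC)/C=C/C=C(\C)[C@@H]1O[C@@H](C)C(C)=C[C@@]1(C)O | intermediate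
15 | [(4R)-2,2-dimethyl-1,3-dioxolan-4-yl]methanol ((R)-solketal) | OC[C@@H]1COC(C)(C)O1 | starting material
16 | (4S)-2,2-dimethyl-1,3-dioxolane-4-carbaldehyde | O=C[C@@H]1COC(C)(C)O1 | intermediate (not isolated)
17 | (2E)-3-[(4R)-2,2-dimethyl-1,3-dioxolan-4-yl]-2-methylprop-2-enal | O=C/C(C)=C/[C@@H]1COC(C)(C)O1 | intermediate
18 | (4S)-4-benzyl-3-propanoyl-1,3-oxazolidin-2-one | CCC(=O)N1[C@@H](Cc2ccccc2)COC1=O | starting material
19 | (4S)-4-benzyl-3-[(2R,3S,4E)-5-[(4R)-2,2-dimethyl-1,3-dioxolan-4-yl]-2,4-dimethyl-3-[(trimethylsilyl)oxy]pent-4-enoyl]-1,3-oxazolidin-2-one | O=C(N1[C@@H](Cc2ccccc2)COC1=O)[C@H](C)[C@H](O[Si](C)(C)C)/C(C)=C/[C@@H]1COC(C)(C)O1 | intermediate (not isolated)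
20 | (4S)-4-benzyl-3-[(2R,3S,4E)-5-[(4R)-2,2-dimethyl-1,3-dioxolan-4-yl]-3-hydroxy-2,4-dimethylpent-4-enoyl]-1,3-oxazolidin-2-one | O=C(N1[C@@H](Cc2ccccc2)COC1=O)[C@H](C)[C@H](O)/C(C)=C/[C@@H]1COC(C)(C)O1 | intermediate
21 | methyl (2R,3S,4E)-5-[(4R)-2,2-dimethyl-1,3-dioxolan-4-yl]-3-hydroxy-2,4-dimethylpent-4-enoate | COC(=O)[C@H](C)[C@H](O)/C(C)=C/[C@@H]1COC(C)(C)O1 | intermediate
22 | methyl (2R,3S,4E)-3-[(tert-butyldimethylsilyl)oxy]-5-[(4R)-2,2-dimethyl-1,3-dioxolan-4-yl]-2,4-dimethylpent-4-enoate | COC(=O)[C@H](C)[C@H](O[Si](C)(C)C(C)(C)C)/C(C)=C/[C@@H]1COC(C)(C)O1 | intermediate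
23 | methyl (2R,3S,4E,6R)-3-[(tert-butyldimethylsilyl)oxy]-6,7-dihydroxy-2,4-dimethylhept-4-enoate | COC(=O)[C@H](C)[C@H](O[Si](C)(C)C(C)(C)C)/C(C)=C/[C@@H](O)CO | intermediate
24 | methyl (2R,3S,4E,6R)-3,7-bis[(tert-butyldimethylsilyl)oxy]-6-hydroxy-2,4-dimethylhept-4-enoate | COC(=O)[C@H](C)[C@H](O[Si](C)(C)C(C)(C)C)/C(C)=C/[C@@H](O)CO[Si](C)(C)C(C)(C)C | intermediate
25 | methyl (2R,3S,4E,6R)-3,7-bis[(tert-butyldimethylsilyl)oxy]-6-{[(1Z)-1-(dimethylamino)prop-1-en-1-yl]oxy}-2,4-dimethylhept-4-enoate | COC(=O)[C@H](C)[C@H](O[Si](C)(C)C(C)(C)C)/C(C)=C/[C@@H](O/C(=C\C)N(C)C)CO[Si](C)(C)C(C)(C)C | intermediate (not isolated)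
26 | methyl (2R,3S,4R,5R)-3-[(tert-butyldimethylsilyl)oxy]-4-[(1E)-3-[(tert-butyldimethylsilyl)oxy]prop-1-en-1-yl]-6-(dimethylamino)-2,4,5-trimethyl-6-oxohexanoate | COC(=O)[C@H](C)[C@H](O[Si](C)(C)C(C)(C)C)[C@](C)(/C=C/CO[Si](C)(C)C(C)(C)C)[C@@H](C)C(=O)N(C)C | intermediate
27 | methyl (2R,3S,4R,5R)-6-(dimethylamino)-3-hydroxy-4-[(1E)-3-hydroxyprop-1-en-1-yl]-2,4,5-trimethyl-6-oxohexanoate | COC(=O)[C@H](C)[C@H](O)[C@](C)(/C=C/CO)[C@@H](C)C(=O)N(C)C | intermediate (not isolated)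
28 | methyl (2R)-2-[(2S,3R,4R)-3-[(1E)-3-hydroxyprop-1-en-1-yl]-3,4-dimethyl-5-oxooxolan-2-yl]propanoate | COC(=O)[C@H](C)[C@@H]1OC(=O)[C@H](C)[C@@]1(C)/C=C/CO | intermediate
29 | methyl (2R)-2-[(2S,3R,4R)-3,4-dimethyl-5-oxo-3-[(1E)-3-oxoprop-1-en-1-yl]oxolan-2-yl]propanoate | COC(=O)[C@H](C)[C@@H]1OC(=O)[C@H](C)[C@@]1(C)/C=C/C=O | intermediate
30 | methyl (2R)-2-[(2S,3R,4R)-3-[(1E,3E)-4-iodobuta-1,3-dien-1-yl]-3,4-dimethyl-5-oxooxolan-2-yl]propanoate | COC(=O)[C@H](C)[C@@H]1OC(=O)[C@H](C)[C@@]1(C)/C=C/C=C/I | intermediate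
31 | methyl (2R)-2-[(2S,3R,4R)-3-[(1E,3E,5E,7E)-8-[(2S,3R,6S)-3-hydroxy-3,5,6-trimethyl-3,6-dihydro-2H-pyran-2-yl]nona-1,3,5,7-tetraen-1-yl]-3,4-dimethyl-5-oxooxolan-2-yl]propanoate | COC(=O)[C@H](C)[C@@H]1OC(=O)[C@H](C)[C@@]1(C)/C=C/C=C/C=C/C=C(\C)[C@@H]1O[C@@H](C)C(C)=C[C@@]1(C)O | target

**Step count and risks**

Total step count: 20. Longest linear sequence: 11 steps (steps 10–20, from 15).

Steps most likely to fail:

1. Step 8. The oxirane may be opened at the tertiary carbon C3 (5-exo closure to a dihydrofuran) or may ionise at C2 with loss of configuration, and hydride transfer may be incompletely face-selective. In the fallback the O1–C2 bond is made intermolecularly by SN2 opening and ring A is closed at C4=C5 by metathesis. It sets out from 7: methylenation (Ph3P=CH2 from Ph3PCH3Br and KOt-Bu, THF, 0 °C) gives (2R,3R)-2-ethenyl-3-[(1E)-1-iodoprop-1-en-2-yl]-2-methyloxirane F1. The potassium alkoxide of (2S)-3-methylbut-3-en-2-ol F2 (from lipase resolution of the commercial racemate; KH, 18-crown-6, THF, 50 °C) opens F1 at the less substituted allylic carbon C2 with inversion, the tertiary C3 being closed to SN2 attack, to give (3R,4S,5E)-6-iodo-3,5-dimethyl-4-{[(2S)-3-methylbut-3-en-2-yl]oxy}hexa-1,5-dien-3-ol F3. Ring-closing metathesis of F3 with the second-generation Grubbs catalyst RuCl2(=CHPh)(PCy3)(H2IMes) in CH2Cl2 at 40 °C forms the trisubstituted C4=C5 bond and comes back to the route at 12.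

2. Step 16. The rearrangement has to build a quaternary carbon next to a silyloxy-bearing centre, so a slow [3,3] shift, elimination of the allylic carbinol to a diene, or leakage through a boat transition state with loss of diastereoselectivity at C3/C4 may occur. The fallback is an ester-enolate (Ireland–Claisen) rearrangement at low temperature, setting out from 24. Acylation (propanoyl chloride, pyridine, DMAP, CH2Cl2, 0 °C) gives methyl (2R,3S,4E,6R)-3,7-bis[(tert-butyldimethylsilyl)oxy]-2,4-dimethyl-6-(propanoyloxy)hept-4-enoate F4. LiN(i-Pr)2 in THF at −78 °C should deprotonate the unhindered propanoate CH2 and not the hindered ester α-CH, and Me3SiCl traps the enolate as the silyl ketene acetal methyl (2R,3S,4E,6R)-3,7-bis[(tert-butyldimethylsilyl)oxy]-2,4-dimethyl-6-({(1E)-1-[(trimethylsilyl)oxy]prop-1-en-1-yl}oxy)hept-4-enoate F5, with methyl cis to the allylic oxygen. On warming to 50 °C it rearranges through the same chair to the silyl ester 6-methyl 1-(trimethylsilyl) (2R,3R,4S,5R)-4-[(tert-butyldimethylsilyl)oxy]-3-[(1E)-3-[(tert-butyldimethylsilyl)oxy]prop-1-en-1-yl]-2,3,5-trimethylhexanedioate F6, which aqueous work-up hydrolyses to (2R,3R,4S,5R)-4-[(tert-butyldimethylsilyl)oxy]-3-[(1E)-3-[(tert-butyldimethylsilyl)oxy]prop-1-en-1-yl]-6-methoxy-2,3,5-trimethyl-6-oxohexanoic acid F7. p-TsOH in MeOH at 50 °C then removes the silyl ethers and closes the lactone, coming back to the route at 28.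

3. Step 7. The magnesium halides formed may open the vinyl oxirane to halohydrins, acyl substitution at the hindered Z ester may be slow, and halogen–magnesium exchange at the alkenyl iodide may compete on prolonged reaction. The fallback is a redox route in which the only organometallic step runs at −78 °C, setting out from 8. i-Bu2AlH (CH2Cl2, −78 °C) gives (2Z)-3-[(2R,3R)-3-[(1E)-1-iodoprop-1-en-2-yl]-2-methyloxiran-2-yl]-2-methylprop-2-en-1-ol F8. Dess–Martin periodinane with NaHCO3 gives (2Z)-3-[(2R,3R)-3-[(1E)-1-iodoprop-1-en-2-yl]-2-methyloxiran-2-yl]-2-methylprop-2-enal F9. MeMgBr (THF, −78 °C) adds to give (3Z)-4-[(2R,3R)-3-[(1E)-1-iodoprop-1-en-2-yl]-2-methyloxiran-2-yl]-3-methylbut-3-en-2-ol (both carbinol epimers) F10, and a second Dess–Martin oxidation comes back to the route at 10.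

**Further compounds**

F1 | step 8 | (2R,3R)-2-ethenyl-3-[(1E)-1-iodoprop-1-en-2-yl]-2-methyloxirane | C=C[C@@]1(C)O[C@@H]1/C(C)=C/I
F2 | step 8 | (2S)-3-methylbut-3-en-2-ol | C=C(C)[C@H](C)O
F3 | step 8 | (3R,4S,5E)-6-iodo-3,5-dimethyl-4-{[(2S)-3-methylbut-3-en-2-yl]oxy}hexa-1,5-dien-3-ol | I/C=C(\C)[C@H](O[C@@H](C)C(C)=C)[C@](C)(O)C=C
F4 | step 16 | methyl (2R,3S,4E,6R)-3,7-bis[(tert-butyldimethylsilyl)oxy]-2,4-dimethyl-6-(propanoyloxy)hept-4-enoate | COC(=O)[C@H](C)[C@H](O[Si](C)(C)C(C)(C)C)/C(C)=C/[C@@H](OC(=O)CC)CO[Si](C)(C)C(C)(C)C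
F5 | step 16 | methyl (2R,3S,4E,6R)-3,7-bis[(tert-butyldimethylsilyl)oxy]-2,4-dimethyl-6-({(1E)-1-[(trimethylsilyl)oxy]prop-1-en-1-yl}oxy)hept-4-enoate | COC(=O)[C@H](C)[C@H](O[Si](C)(C)C(C)(C)C)/C(C)=C/[C@@H](O/C(O[Si](C)(C)C)=C\C)CO[Si](C)(C)C(C)(C)C
F6 | step 16 | 6-methyl 1-(trimethylsilyl) (2R,3R,4S,5R)-4-[(tert-butyldimethylsilyl)oxy]-3-[(1E)-3-[(tert-butyldimethylsilyl)oxy]prop-1-en-1-yl]-2,3,5-trimethylhexanedioate | COC(=O)[C@H](C)[C@H](O[Si](C)(C)C(C)(C)C)[C@](C)(/C=C/CO[Si](C)(C)C(C)(C)C)[C@@H](C)C(=O)O[Si](C)(C)C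
F7 | step 16 | (2R,3R,4S,5R)-4-[(tert-butyldimethylsilyl)oxy]-3-[(1E)-3-[(tert-butyldimethylsilyl)oxy]prop-1-en-1-yl]-6-methoxy-2,3,5-trimethyl-6-oxohexanoic acid | COC(=O)[C@H](C)[C@H](O[Si](C)(C)C(C)(C)C)[C@](C)(/C=C/CO[Si](C)(C)C(C)(C)C)[C@@H](C)C(=O)O
F8 | step 7 | (2Z)-3-[(2R,3R)-3-[(1E)-1-iodoprop-1-en-2-yl]-2-methyloxiran-2-yl]-2-methylprop-2-en-1-ol | OC/C(C)=C\[C@@]1(C)O[C@@H]1/C(C)=C/I
F9 | step 7 | (2Z)-3-[(2R,3R)-3-[(1E)-1-iodoprop-1-en-2-yl]-2-methyloxiran-2-yl]-2-methylprop-2-enal | O=C/C(C)=C\[C@@]1(C)O[C@@H]1/C(C)=C/I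
F10 | step 7 | (3Z)-4-[(2R,3R)-3-[(1E)-1-iodoprop-1-en-2-yl]-2-methyloxiran-2-yl]-3-methylbut-3-en-2-ol (both carbinol epimers) | CC(O)/C(C)=C\[C@@]1(C)O[C@@H]1/C(C)=C/I
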